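## Structural features

The target is a single γ-butyrolactone ring, numbered here O1, C2 (carbonyl), C3, C4, C5; the systematic names used below number the ring the other way round, so the chain carbon is C2 and the acid carbon C3 of the oxolane. C3 carries an exocyclic methylene conjugated with the C2 carbonyl, C4 a free carboxylic acid, and C5 an unbranched thirteen-carbon chain that ends in a primary acetate. C4 (S) and C5 (R) are the only stereocentres; they are adjacent, and the acid and the chain are trans on the ring. The α-methylene lactone is a Michael acceptor, and under base or heat its double bond can move into the ring between C3 and C4, which would also erase the C4 centre. The acetate does not tolerate alkoxides or strong amide bases, and the acid must end up free. The real difficulty is twofold: setting the C4/C5 pair, in absolute and relative terms, next to a featureless alkyl chain, and introducing the C3 methylene late without base damage to C4 or to the acetate. The key step uses the fact that, once C5 is a ketone, the C4–H lies between that ketone and the carbonyl of the C4 ester; C4 then epimerises freely, so one enantioselective reduction at C5 can fix both centres.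

## Logic of the disconnections

**11 ⇒ 10.** The acetyl–oxygen bond at the chain terminus is cut. The only well-established way of building the C3 methylene on this kind of lactone acid uses hot MeOMgOCO2Me, which an acetate is not expected to survive. The acetate is therefore treated as a temporary group on the way in and is put on last, under neutral conditions. The forward step must acylate a primary alcohol without base and without activating the ring acid.

**10 ⇒ 9 ⇒ 8.** The exocyclic C3=CH2 bond is cut first, then the C3–CO2H bond. The methylene is the most fragile feature and is made last on the carbon skeleton; the decarboxylative Mannich reaction that makes it needs a malonic-type acid at C3, which comes from carboxylation of the C3–H2 of 8. The gain is that 8 has no alkene. The demand is carboxylation at C3 only, with C4 shielded as its carboxylate and not epimerised.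

**8 ⇒ 7.** The benzyl–oxygen bond of the C4 ester is cut. The acid is carried as a benzyl ester and released by hydrogenolysis while the molecule still has no alkene. No selectivity problem arises.

**7 ⇒ 6.** The O1–C2 lactone bond is cut, which opens the ring to an acyclic β-hydroxy diester. In the forward sense the carbinol can only close onto the CH2-ester (the other ester would give a four-membered ring). In 7 the only enolisable stereocentre is C4, so a base can move any cis material to trans. The demand is retention at both centres and a base loading low enough not to open the ring.

**6 ⇒ 5.** No skeletal bond is cut; the C5–H and O–H bonds are removed and C5 becomes a ketone. Both stereocentres disappear in this one move, because 5 is racemic and configurationally labile at C4. The forward step needs a catalyst that selects the ketone face whatever the configuration at C4, and racemisation that is faster than reduction. The ketone of 5 carries sp3 carbon on both sides, so a catalyst that recognises the β-keto ester by chelation is preferred to one that relies on an aryl group at the ketone. Reduction by hydrogenation with a diphosphine complex is chosen for this reason.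

**5 ⇒ 3 + 4.** The C4–C5 bond is cut. The ketone and the distal ester of 5 are in a 1,4-relationship, which calls for an acyl donor of reversed polarity, here an acyl radical from 3. The acceptor 4 is symmetrical, so no regiochemistry arises. The diester is kept as the dibenzyl compound: a symmetrical diester is required for this step, the benzyl ester survives lactonisation (so that C4 can still be equilibrated in 7), and it is later removed under neutral conditions. The demand is addition of the acyl radical faster than decarbonylation, and hydrogen abstraction at the formyl C–H only.

**3 ⇒ 2 ⇒ 1.** No skeletal bond is cut. The aldehyde comes from oxidation of a primary alcohol, and the monoacetate from statistical acylation of the symmetrical diol. The demands are that the oxidation stops at the aldehyde and that unreacted diol is recycled.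

## Other disconnections considered

**Alternative 1:** The cut is the C3–C4 bond of the lactone, traced back to a cyclopropane.
- Forward key step: A1 (methyl furan-2-carboxylate) and A2 (ethyl diazoacetate) would be joined by a carbene of monovalent copper, generated from A3 (CuOTf) and a C2-symmetric bis(oxazoline). It adds to the unsubstituted ring double bond of A1 and gives A4, 6-ethyl 3-methyl (1R,5R,6R)-2-oxabicyclo[3.1.0]hex-3-ene-3,6-dicarboxylate. One new C–C bond becomes C3–C4. The other is sacrificed later: after ozonolysis of the remaining enol ether, addition of a thirteen-carbon chain nucleophile to the liberated aldehyde and treatment with base, the cyclopropane opens by retro-aldol cleavage and the chain carbinol lactonises.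
- In its favour: C4 is fixed early, irreversibly and under catalyst control, on cheap achiral materials. On the permanence of C4 this plan is the better one, since the chosen route relies on a dynamic resolution backed by an equilibration.
- Against it here: the chain must be delivered as an organometallic reagent with a masked terminal oxygen; C5 is set by 1,2-induction and not by a catalyst; C4 emerges as an aldehyde that needs a further oxidation; a diazo compound must be handled.
- Comparison: both plans converge on the same lactone acid and share the late methylenation, so they are equal there. The alternative forms two skeletal bonds in its key step where the chosen one forms none. The chosen plan should be shorter by about three steps.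

**Alternative 2:** The cut is the bond between C4 and the carboxyl carbon.
- Forward key step: A5, the tributylstannylmethyl ether of a (5R)-2,5-dihydrofuran-3-ylmethanol carrying the silyl-protected chain, would undergo tin–lithium exchange with A6 (n-BuLi). The α-alkoxymethyl carbanion attacks the ring alkene carbon next to the chain-bearing carbon in a Wittig–Still [2,3] shift, anti to the chain, and the double bond moves to the exocyclic position. The product is A7, [(2R,3R)-2-[13-(tert-butyldiphenylsilyloxy)tridecyl]-4-methylidenetetrahydrofuran-3-yl]methanol.
- In its favour: the exocyclic methylene and the C4 branch are created together in a concerted step at low temperature, so no late carboxylation–Mannich sequence is needed. On the methylene problem this alternative is the better.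
- Against it here: A7 is at the wrong oxidation level at two carbons. The ring CH2 next to oxygen must become the lactone carbonyl by an allylic ether oxidation in the presence of the alkene, and CH2OH must become CO2H. The silyl ether must be exchanged for the acetate, tin is used stoichiometrically, and the C5 centre must already be present in enantiopure A5, which needs its own asymmetric synthesis.
- Comparison: on relative stereocontrol the plans are equal (1,2-induction in a ring versus equilibration to trans). On absolute control the chosen plan is better because it creates it catalytically. The alternative is expected to be longer.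

**Alternative 3:** The cut is the C5–C6 bond between ring and chain.
- Forward key step: A8 (the cis lactone of natural isocitric acid as its 3-tert-butyl ester and 2-N-hydroxyphthalimide ester) and A9 (the N-hydroxyphthalimide ester of 14-acetoxytetradecanoic acid) would be reduced at a cathode in the presence of A10 (NiCl2·glyme) and a bipyridine ligand. Both lose CO2 and the two alkyl fragments are joined at nickel, the new bond forming on the ring face away from the C4 ester. The product is A11, tert-butyl (2R,3S)-2-(13-acetoxytridecyl)-5-oxooxolane-3-carboxylate.
- In its favour: C4 comes from the chiral pool without any resolution, the coupling is convergent and should tolerate the acetate, and the tert-butyl analogue of 7 is reached in fewer steps. On step economy up to the lactone ester, and on the origin of the C4 configuration, this alternative is the equal or the better of the chosen plan.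
- Against it here: two alkyl radical precursors tend to homo-couple statistically unless one is used in excess. C5 rests only on induction from the neighbouring ester and cannot be corrected afterwards, whereas in the chosen plan C5 is set by the catalyst and the correctable centre is C4. The two carboxyls of the lactone must first be told apart.
- Comparison: from the lactone ester onwards the endgame (ester cleavage, C3 carboxylation, Mannich methylenation, fate of the acetate) is the same, so the plans are equal there. The alternative forms a skeletal bond by a less selective radical process; the chosen key step forms none.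

Key step: step 4

Remark on the structures: syn-configured 6 (S at the succinate carbon, R at the carbinol) closes to the trans lactone with 4S,5R, which is (2R,3S) in oxolane numbering and is the configuration of the target; the descriptors of 5, 6 and 11 are mutually consistent and needed no correction.

Assumption: the ω-acetate is taken to be cleaved by MeOMgOCO2Me at 135 °C. It is therefore re-installed in step 9; material that keeps it through steps 7 and 8 is already 11 and passes step 9 unchanged.

## Route

Step 1
Reactants: 1 tetradecane-1,14-diol
Product: 2 14-hydroxytetradecyl acetate
Conditions: Ac2O (1.0 equiv), 1 (2.0 equiv), pyridine, THF, 45 °C; recovered 1 recycled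
Reagents that add atoms: acetic anhydride, CC(=O)OC(C)=O
Why: O-acylation (nucleophilic acyl substitution) with the diol in excess, so that the statistical mixture is mainly diol and monoacetate, which differ enough in polarity to be separated; the two hydroxyls are equivalent, so mono versus bis is the only selectivity question.

Step 2
Reactants: 2 14-hydroxytetradecyl acetate
Product: 3 14-oxotetradecyl acetate (14-acetoxytetradecanal)
Conditions: TEMPO (10 mol %), PhI(OAc)2 (1.1 equiv), CH2Cl2, rt
Reagents that add atoms: none
Why: oxoammonium-mediated oxidation of a primary alcohol (TEMPO/PhI(OAc)2); without water it should stop at the aldehyde, and the acetate is inert.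

Step 3
Reactants: 3 14-oxotetradecyl acetate; 4 dibenzyl fumarate
Product: 5 dibenzyl 2-(14-acetoxytetradecanoyl)butanedioate (racemic)
Conditions: (n-Bu4N)4[W10O32] (2 mol %), 4 (1.3 equiv), MeCN, 390 nm LED, rt, Ar
Reagents that add atoms: none
Why: photocatalytic hydroacylation (Giese-type addition of an acyl radical): the excited [W10O32]4− anion abstracts the formyl hydrogen, the nucleophilic acyl radical adds to the electron-poor alkene, and the adduct radical takes the hydrogen back from the reduced catalyst. The acceptor is symmetrical, so only one constitution can form, and the new centre is racemic, which is what step 4 requires.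

Step 4
Reactants: 5 dibenzyl 2-(14-acetoxytetradecanoyl)butanedioate
Product: 6 dibenzyl (2S)-2-[(1R)-14-acetoxy-1-hydroxytetradecyl]butanedioate
Conditions: [RuCl(p-cymene)((R)-BINAP)]Cl (1 mol %), H2 (60 bar), CH2Cl2, 50 °C
Reagents that add atoms: none
Why: Noyori-type asymmetric hydrogenation of an α-substituted β-keto ester with dynamic kinetic resolution. The ketone and the carbonyl of the ester on C4 chelate the divalent ruthenium monohydride formed from the precatalyst and H2, and hydride passes to the ketone carbon inside this six-membered chelate; with (R)-BINAP the open quadrant exposes the Si face, so the carbinol is formed as R, as for simple 3-oxoalkanoates with this ligand. The C4–H lies between ketone and ester, so the two enantiomers of 5 interconvert through the enol faster than either is hydrogenated, and the enantiomer that leads to the syn product is consumed preferentially, which gives the 2S centre; the closest known case is the hydrogenation of 2-(acylaminomethyl)-3-oxobutanoates, which gives the same syn-(2S,3R) pattern with (R)-BINAP. No skeletal bond forms and no ring closes. C5 is under catalyst control and C4 under dynamic resolution, and C4 stays correctable in step 5 because it is the only enolisable centre of 7. The step needs chemoselectivity for the ketone: this complex is not a hydrogenolysis catalyst for benzyl esters, and the aprotic solvent excludes transesterification and favours enolisation over direct hydrogenation. A chelation-based catalyst is used because the ketone has sp3 carbon on both sides and offers no aryl group for a transfer-hydrogenation catalyst to recognise.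

Step 5
Reactants: 6 dibenzyl (2S)-2-[(1R)-14-acetoxy-1-hydroxytetradecyl]butanedioate
Product: 7 benzyl (2R,3S)-2-(13-acetoxytridecyl)-5-oxooxolane-3-carboxylate
Conditions: TsOH·H2O (5 mol %), toluene, 60 °C; then DBU (0.3 equiv), 60 °C
Reagents that add atoms: none
Why: acid-catalysed intramolecular transesterification (5-exo-trig lactonisation): the carbinol can reach only the CH2-ester carbonyl without strain, so one lactone forms, with retention at C4 and C5. DBU then equilibrates C4, the only enolisable stereocentre, so that lactone from any anti-configured reduction product drains into the more stable trans isomer 7; it is kept substoichiometric because β-elimination of the ring carboxylate from the same enolate would use up one equivalent of base per molecule lost.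

Step 6
Reactants: 7 benzyl (2R,3S)-2-(13-acetoxytridecyl)-5-oxooxolane-3-carboxylate
Product: 8 (2R,3S)-2-(13-acetoxytridecyl)-5-oxooxolane-3-carboxylic acid
Conditions: H2 (1 atm), 10% Pd/C, EtOAc, rt
Reagents that add atoms: none
Why: hydrogenolysis of a benzyl ester under neutral conditions; it is placed here because the molecule has no alkene yet, and lactone, acetate and both stereocentres are unaffected.

Step 7
Reactants: 8 (2R,3S)-2-(13-acetoxytridecyl)-5-oxooxolane-3-carboxylic acid
Product: 9 (2R,3S)-2-(13-hydroxytridecyl)-5-oxooxolane-3,4-dicarboxylic acid (configuration at oxolane C4 not defined; crude, used at once)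
Conditions: MeOMgOCO2Me (2 M in DMF, 30 equiv), 135 °C, N2, 48 h; then 6 M HCl, 0 °C
Reagents that add atoms: magnesium methyl carbonate (methoxymagnesium methyl carbonate), COC(=O)O[Mg]OC
Why: Stiles carboxylation: the reagent turns the C4 acid into its carboxylate, which takes the C4–H out of play, and carboxylates C3, the only remaining enolisable position; the product is held by chelation to Mg2+ until acidification. The ω-acetate is expected to be transesterified to methyl acetate under these conditions; any molecule that keeps it reaches 11 one step early.

Step 8
Reactants: 9 (2R,3S)-2-(13-hydroxytridecyl)-5-oxooxolane-3,4-dicarboxylic acid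
Product: 10 (2R,3S)-2-(13-hydroxytridecyl)-4-methylidene-5-oxooxolane-3-carboxylic acid
Conditions: 37% aq. HCHO, PhNHMe, NaOAc, AcOH, rt
Reagents that add atoms: formaldehyde, C=O
Why: decarboxylative Mannich methylenation: the iminium ion from formaldehyde and N-methylaniline alkylates the malonic-type C3 position, and loss of CO2 with expulsion of the amine gives the exocyclic alkene. The buffered acidic medium does not enolise C4, so both stereocentres and the position of the double bond are kept.

Step 9
Reactants: 10 (2R,3S)-2-(13-hydroxytridecyl)-4-methylidene-5-oxooxolane-3-carboxylic acid
Product: 11 (2R,3S)-2-(13-acetoxytridecyl)-4-methylidene-5-oxooxolane-3-carboxylic acid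
Conditions: vinyl acetate (5 equiv), immobilised Candida antarctica lipase B, MTBE, 30 °C
Reagents that add atoms: vinyl acetate, C=COC(C)=O
Why: lipase-catalysed transesterification of a primary alcohol with an enol ester; the vinyl alcohol released tautomerises to acetaldehyde, which makes the acylation irreversible. No base is present, so the exocyclic double bond cannot migrate into the ring, and the hindered ring acid is neither activated nor accepted by the enzyme as an acyl donor.

## Compound list

1 | tetradecane-1,14-diol | OCCCCCCCCCCCCCCO | starting material
2 | 14-hydroxytetradecyl acetate | CC(=O)OCCCCCCCCCCCCCCO | intermediate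
3 | 14-oxotetradecyl acetate (14-acetoxytetradecanal) | CC(=O)OCCCCCCCCCCCCCC=O | intermediate
4 | dibenzyl fumarate | O=C(/C=C/C(=O)OCc1ccccc1)OCc1ccccc1 | starting material
5 | dibenzyl 2-(14-acetoxytetradecanoyl)butanedioate (racemic) | CC(=O)OCCCCCCCCCCCCCC(=O)C(CC(=O)OCc1ccccc1)C(=O)OCc1ccccc1 | intermediate
6 | dibenzyl (2S)-2-[(1R)-14-acetoxy-1-hydroxytetradecyl]butanedioate | O[C@H](CCCCCCCCCCCCCOC(C)=O)[C@H](CC(=O)OCc1ccccc1)C(=O)OCc1ccccc1 | intermediate
7 | benzyl (2R,3S)-2-(13-acetoxytridecyl)-5-oxooxolane-3-carboxylate | C1C(=O)O[C@H](CCCCCCCCCCCCCOC(C)=O)[C@H]1C(=O)OCc2ccccc2 | intermediate
8 | (2R,3S)-2-(13-acetoxytridecyl)-5-oxooxolane-3-carboxylic acid | C1C(=O)O[C@H](CCCCCCCCCCCCCOC(C)=O)[C@H]1C(=O)O | intermediate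
9 | (2R,3S)-2-(13-hydroxytridecyl)-5-oxooxolane-3,4-dicarboxylic acid (oxolane C4 undefined) | OC(=O)C1C(=O)O[C@H](CCCCCCCCCCCCCO)[C@H]1C(=O)O | intermediate
10 | (2R,3S)-2-(13-hydroxytridecyl)-4-methylidene-5-oxooxolane-3-carboxylic acid | C=C1C(=O)O[C@H](CCCCCCCCCCCCCO)[C@H]1C(=O)O | intermediate
11 | (2R,3S)-2-(13-acetoxytridecyl)-4-methylidene-5-oxooxolane-3-carboxylic acid | C=C1C(=O)O[C@H](CCCCCCCCCCCCCOC(C)=O)[C@H]1C(=O)O | target

## Step count and least certain steps

Total: 9 steps. Longest linear sequence: 9 steps, from 1 to 11; 4 enters at step 3.

**Step 4 (key step).** The most likely failure is incomplete funnelling at C4: the two enantiomers of 5 may be hydrogenated at similar rates, or hydrogenation may outrun enolisation, so that syn and anti products form together. This is absorbed by step 5. The less likely but more serious failure is loss of facial selectivity at the ketone if the distal ester competes with the C4 ester for chelation; C5 cannot be corrected later. Partial lactonisation in the flask would be harmless.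
Fallback, from 3, returning at 8: an auxiliary-controlled syn-aldol reaction in place of the reduction. (4S)-4-Benzyl-1,3-oxazolidin-2-one is N-acylated with methyl 4-chloro-4-oxobutanoate (n-BuLi, THF, −78 °C) to methyl 4-[(4S)-4-benzyl-2-oxo-1,3-oxazolidin-3-yl]-4-oxobutanoate F4. Its boron Z-enolate (Bu2BOTf, i-Pr2NEt, CH2Cl2, −78 to 0 °C) adds to 3 through a Zimmerman–Traxler transition state and should give the Evans syn adduct, methyl (3S,4R)-17-acetoxy-3-[(4S)-4-benzyl-2-oxo-1,3-oxazolidine-3-carbonyl]-4-hydroxyheptadecanoate F5. This closes (cat. TsOH, toluene) to (4S)-3-[(2R,3S)-2-(13-acetoxytridecyl)-5-oxooxolane-3-carbonyl]-4-benzyl-1,3-oxazolidin-2-one F6, and LiOH/H2O2 (THF/H2O, 0 °C) cleaves the imide to 8. Any acid that loses its acetate here is equally usable, since step 7 removes the acetate anyway.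

**Step 3.** Hydrogen abstraction may not be confined to the formyl C–H: the twelve chain methylenes and the benzylic positions of 4 compete. The acyl radical may also decarbonylate before it adds.
Fallback, from 2, returning at 5: polar construction of the same bond set. Oxidation of 2 (TEMPO, PhI(OAc)2, MeCN/H2O) gives 14-acetoxytetradecanoic acid F1. Acylation of Meldrum's acid (DCC, DMAP, CH2Cl2) gives 5-(14-acetoxy-1-hydroxytetradecylidene)-2,2-dimethyl-1,3-dioxane-4,6-dione F2. Heating with benzyl alcohol (toluene, 90 °C) gives benzyl 16-acetoxy-3-oxohexadecanoate F3, and C-alkylation with benzyl bromoacetate (K2CO3, acetone) gives 5.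

**Step 5.** The C4 enolate needed for epimerisation can also expel the ring carboxylate by β-elimination (the ring-opening known from the Stobbe condensation), or the equilibration may be too slow with an amidine base.
Fallback, from 6, returning at 7: separation in place of equilibration. The lactonisation is run with acid only and the minor C4-epimeric lactone is removed by chromatography at the stage of 7, or by crystallisation after step 6, at the cost of the material in the cis series.

**Step 7.** Two days at 135 °C in a basic medium invite incomplete carboxylation, decomposition, and premature decarboxylation during the acidic work-up; the acetate may also be cleaved only in part, which step 9 corrects.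
Fallback, from 8, returning at 10: a dianion Mannich route under kinetic conditions. Methanolysis of the acetate (K2CO3, MeOH; then aq. HCl to re-close the lactone) gives (2R,3S)-2-(13-hydroxytridecyl)-5-oxooxolane-3-carboxylic acid F7. Silylation (TBSCl, imidazole, DMF; aqueous work-up to hydrolyse the silyl ester) gives (2R,3S)-2-[13-(tert-butyldimethylsilyloxy)tridecyl]-5-oxooxolane-3-carboxylic acid F8. The dianion (NaN(SiMe3)2, 2.3 equiv, THF, −78 °C) is trapped at C3 with [CH2=NMe2]I; quaternisation (MeI) and elimination (aq. NaHCO3) give (2R,3S)-2-[13-(tert-butyldimethylsilyloxy)tridecyl]-4-methylidene-5-oxooxolane-3-carboxylic acid F9. Desilylation (AcOH/THF/H2O) gives 10.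

## Further compounds

F1 | step 3 | 14-acetoxytetradecanoic acid | CC(=O)OCCCCCCCCCCCCCC(=O)O
F2 | step 3 | 5-(14-acetoxy-1-hydroxytetradecylidene)-2,2-dimethyl-1,3-dioxane-4,6-dione | CC(=O)OCCCCCCCCCCCCCC(O)=C1C(=O)OC(C)(C)OC1=O
F3 | step 3 | benzyl 16-acetoxy-3-oxohexadecanoate | CC(=O)OCCCCCCCCCCCCCC(=O)CC(=O)OCc1ccccc1
F4 | step 4 | methyl 4-[(4S)-4-benzyl-2-oxo-1,3-oxazolidin-3-yl]-4-oxobutanoate | COC(=O)CCC(=O)N1C(=O)OC[C@@H]1Cc1ccccc1
F5 | step 4 | methyl (3S,4R)-17-acetoxy-3-[(4S)-4-benzyl-2-oxo-1,3-oxazolidine-3-carbonyl]-4-hydroxyheptadecanoate | O[C@H](CCCCCCCCCCCCCOC(C)=O)[C@H](CC(=O)OC)C(=O)N1C(=O)OC[C@@H]1Cc1ccccc1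
F6 | step 4 | (4S)-3-[(2R,3S)-2-(13-acetoxytridecyl)-5-oxooxolane-3-carbonyl]-4-benzyl-1,3-oxazolidin-2-one | C1C(=O)O[C@H](CCCCCCCCCCCCCOC(C)=O)[C@H]1C(=O)N2C(=O)OC[C@@H]2Cc3ccccc3
F0 | step 5 | none | none
F7 | step 7 | (2R,3S)-2-(13-hydroxytridecyl)-5-oxooxolane-3-carboxylic acid | C1C(=O)O[C@H](CCCCCCCCCCCCCO)[C@H]1C(=O)O
F8 | step 7 | (2R,3S)-2-[13-(tert-butyldimethylsilyloxy)tridecyl]-5-oxooxolane-3-carboxylic acid | C1C(=O)O[C@H](CCCCCCCCCCCCCO[Si](C)(C)C(C)(C)C)[C@H]1C(=O)O
F9 | step 7 | (2R,3S)-2-[13-(tert-butyldimethylsilyloxy)tridecyl]-4-methylidene-5-oxooxolane-3-carboxylic acid | C=C1C(=O)O[C@H](CCCCCCCCCCCCCO[Si](C)(C)C(C)(C)C)[C@H]1C(=O)O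
A1 | alternative 1 | methyl furan-2-carboxylate | COC(=O)c1ccco1
A2 | alternative 1 | ethyl diazoacetate | CCOC(=O)C=[N+]=[N-]
A3 | alternative 1 | copper triflate, CuOTf | [Cu+].[O-]S(=O)(=O)C(F)(F)F
A4 | alternative 1 | 6-ethyl 3-methyl (1R,5R,6R)-2-oxabicyclo[3.1.0]hex-3-ene-3,6-dicarboxylate | COC(=O)C1=C[C@@H]2[C@@H](C(=O)OCC)[C@@H]2O1
A5 | alternative 2 | tributyl[({(5R)-5-[13-(tert-butyldiphenylsilyloxy)tridecyl]-2,5-dihydrofuran-3-yl}methoxy)methyl]stannane | CCCC[Sn](CCCC)(CCCC)COCC1=C[C@@H](CCCCCCCCCCCCCO[Si](c2ccccc2)(c2ccccc2)C(C)(C)C)OC1
A6 | alternative 2 | n-butyllithium, n-BuLi | [Li]CCCC
A7 | alternative 2 | [(2R,3R)-2-[13-(tert-butyldiphenylsilyloxy)tridecyl]-4-methylidenetetrahydrofuran-3-yl]methanol | C=C1CO[C@H](CCCCCCCCCCCCCO[Si](c2ccccc2)(c2ccccc2)C(C)(C)C)[C@H]1CO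
A8 | alternative 3 | 3-tert-butyl 2-(1,3-dioxoisoindolin-2-yl) (2R,3S)-5-oxooxolane-2,3-dicarboxylate | C1C(=O)O[C@@H](C(=O)ON2C(=O)c3ccccc3C2=O)[C@H]1C(=O)OC(C)(C)C
A9 | alternative 3 | 1,3-dioxoisoindolin-2-yl 14-acetoxytetradecanoate | CC(=O)OCCCCCCCCCCCCCC(=O)ON1C(=O)c2ccccc2C1=O
A10 | alternative 3 | nickel dichloride 1,2-dimethoxyethane complex, NiCl2·glyme | [Ni+2].[Cl-].[Cl-].COCCOC
A11 | alternative 3 | tert-butyl (2R,3S)-2-(13-acetoxytridecyl)-5-oxooxolane-3-carboxylate | C1C(=O)O[C@H](CCCCCCCCCCCCCOC(C)=O)[C@H]1C(=O)OC(C)(C)C
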